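Strategy (longipinane numbering: C1 ketone, C2=C3 alkene, C4 and C11 bridgeheads, C5 and C10 one-carbon bridges). Everything rests on detaching the enone bridge C1–C2–C3 from the cyclobutane ring C4–C5–C11–C10, so that C1–C11 and C3–C4 arise together. The precursor is a bicyclo[1.1.0]butane ester whose central bond joins C4 and C11 and whose wing carbons C5 and C10 carry the future seven-ring arms exo. A copper-catalysed (Z)-alkenyl Grignard adds to C4 with strain release; the C11 enolate set free acylates on the tethered Weinreb amide, closing the bicyclo[3.1.1]heptenone in one operation. Radical decarboxylation, Claisen closure of the seven-membered ring and directed reductions follow.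

Key step: step 13

Remark: the ester on the CH2O group is read from the SMILES as (Z)-2-methylbut-2-enoate (angelate); C6–C9 is the four-carbon bridge and C15 the oxygenated carbon on C6; compounds 1, 2, 5 and 18 are taken as commercially available.

Step 1
Reactants: 1 3,3-dimethoxybutan-2-one; 2 diethyl [2-[methoxy(methyl)amino]-2-oxoethyl]phosphonate
Product: 3 (E)-N,4,4-trimethoxy-N,3-dimethylpent-2-enamide
Conditions: NaH, THF, 0 °C to reflux
Reagents that add atoms: none
Why: Horner–Wadsworth–Emmons olefination of the ketone; the bulky ketal carbon should end trans to the amide carbonyl, and any (Z) isomer is removed by chromatography.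

Step 2
Reactants: 3 (E)-N,4,4-trimethoxy-N,3-dimethylpent-2-enamide
Product: 4 (E)-4,4-dimethoxy-3-methylpent-2-enal
Conditions: i-Bu2AlH, THF, −78 °C; aq. KNaC4H4O6
Reagents that add atoms: none
Why: Weinreb amide reduction should stop at the aldehyde because the chelated aluminium hemiaminal survives until the neutral work-up, which also spares the ketal.

Step 3
Reactants: 4 (E)-4,4-dimethoxy-3-methylpent-2-enal; 5 (S)-4-benzyl-3-propanoyl-1,3-oxazolidin-2-one
Product: 6 (S)-4-benzyl-3-[(2S,3R,4E)-3-hydroxy-6,6-dimethoxy-2,5-dimethylhept-4-enoyl]-1,3-oxazolidin-2-one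
Conditions: 5, n-Bu2BOTf, i-Pr2NEt, CH2Cl2, −78 to 0 °C; then 4, −78 to 0 °C; pH 7 buffer (NaH2PO4/Na2HPO4), MeOH, H2O2
Reagents that add atoms: none
Why: Evans syn-aldol reaction; the (Z)-boron enolate reacts through a Zimmerman–Traxler chair on the face left open by the benzyl group, which sets C2 (S) and the carbinol C3 (R).

Step 4
Reactants: 6 (S)-4-benzyl-3-[(2S,3R,4E)-3-hydroxy-6,6-dimethoxy-2,5-dimethylhept-4-enoyl]-1,3-oxazolidin-2-one
Product: 7 methyl (2S,3R,4E)-3-hydroxy-6,6-dimethoxy-2,5-dimethylhept-4-enoate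
Conditions: NaOMe (cat.), MeOH, 0 °C
Reagents that add atoms: methanol, SMILES CO
Why: Methanolysis (transacylation) at the exocyclic imide carbonyl releases the auxiliary; short contact at 0 °C should avoid retro-aldol cleavage.

Step 5
Reactants: 7 methyl (2S,3R,4E)-3-hydroxy-6,6-dimethoxy-2,5-dimethylhept-4-enoate
Product: 8 methyl (2R,3R,4E)-3-hydroxy-2-(hydroxymethyl)-6,6-dimethoxy-2,5-dimethylhept-4-enoate
Conditions: LiN(i-Pr)2 (2.5 equiv), THF, −78 to −20 °C; CH2O (gas), −78 °C; AcOH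
Reagents that add atoms: formaldehyde, SMILES C=O
Why: Fráter–Seebach reaction; the chelated alkoxide–enolate dianion should take up formaldehyde on the face opposite the alkenyl group of the carbinol carbon, setting the quaternary C2 (R) anti to the hydroxyl, while the old C2 configuration is erased in the enolate.

Step 6
Reactants: 8 methyl (2R,3R,4E)-3-hydroxy-2-(hydroxymethyl)-6,6-dimethoxy-2,5-dimethylhept-4-enoate
Product: 10 methyl (2R,3R,4E)-3-acetoxy-2-[(tert-butyldiphenylsilyl)oxymethyl]-6,6-dimethoxy-2,5-dimethylhept-4-enoate, via silyl ether 9 (not isolated)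
Conditions: t-BuPh2SiCl, imidazole, DMF, 0 °C to rt; then Ac2O, DMAP, rt
Reagents that add atoms: tert-butyl(chloro)diphenylsilane, SMILES CC(C)(C)[Si](Cl)(c1ccccc1)c1ccccc1; acetic anhydride, SMILES CC(=O)OC(C)=O
Why: Silylation should select the primary alcohol over the hindered allylic secondary one, which is then acetylated in the same flask (DMAP-catalysed acyl transfer); no stereocentre is touched.

Step 7
Reactants: 10 methyl (2R,3R,4E)-3-acetoxy-2-[(tert-butyldiphenylsilyl)oxymethyl]-6,6-dimethoxy-2,5-dimethylhept-4-enoate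
Product: 13 (3S,4E,6S)-6-[(tert-butyldiphenylsilyl)oxymethyl]-3-(1,1-dimethoxyethyl)-7-methoxy-3,6-dimethyl-7-oxohept-4-enoic acid, via silyl ketene acetal 11 (not isolated), via trimethylsilyl ester 12 (not isolated)
Conditions: LiN(i-Pr)2, Me3SiCl, Et3N, THF, −78 °C, then 60 °C; aq. citric acid (pH 5)
Reagents that add atoms: none
Why: Ireland–Claisen rearrangement; a chair with the quaternary substituent of the carbinol carbon equatorial should give the (E)-alkene and pass the C3–O configuration suprafacially to the new quaternary carbon C3 (S), the cis-methyl being axial and the ketal carbon equatorial.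

Step 8
Reactants: 13 (3S,4E,6S)-6-[(tert-butyldiphenylsilyl)oxymethyl]-3-(1,1-dimethoxyethyl)-7-methoxy-3,6-dimethyl-7-oxohept-4-enoic acid
Product: 14 7-tert-butyl 1-methyl (2S,3E,5S)-2-[(tert-butyldiphenylsilyl)oxymethyl]-5-(1,1-dimethoxyethyl)-2,5-dimethylhept-3-enedioate
Conditions: tert-butyl 2,2,2-trichloroacetimidate, cyclohexane/CH2Cl2, rt
Reagents that add atoms: tert-butyl 2,2,2-trichloroacetimidate, SMILES CC(C)(C)OC(=N)C(Cl)(Cl)Cl
Why: tert-Butylation of the acid with the imidate runs without added acid, so the ketal and the silyl ether should survive.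

Step 9
Reactants: 14 7-tert-butyl 1-methyl (2S,3E,5S)-2-[(tert-butyldiphenylsilyl)oxymethyl]-5-(1,1-dimethoxyethyl)-2,5-dimethylhept-3-enedioate
Product: 16 7-tert-butyl 1-methyl (2S,3E,5R)-2-[(tert-butyldiphenylsilyl)oxymethyl]-6-diazo-5-(1,1-dimethoxyethyl)-2,5-dimethylhept-3-enedioate, via trifluoroacetyl ester 15 (not isolated)
Conditions: LiN(SiMe3)2, THF, −78 °C; CF3CO2CH2CF3; then MeSO2N3, Et3N, H2O, MeCN, rt
Reagents that add atoms: methanesulfonyl azide, SMILES CS(=O)(=O)N=[N+]=[N-]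
Why: Deacylative (detrifluoroacetylative) diazo transfer; the only enolisable ester is trifluoroacetylated, takes up the diazo group and loses the trifluoroacetyl group, and no stereocentre is affected (the C5 descriptor changes only by priority).

Step 10
Reactants: 16 7-tert-butyl 1-methyl (2S,3E,5R)-2-[(tert-butyldiphenylsilyl)oxymethyl]-6-diazo-5-(1,1-dimethoxyethyl)-2,5-dimethylhept-3-enedioate
Product: 17 tert-butyl 2-exo-[(2S)-1-[(tert-butyldiphenylsilyl)oxy]-3-methoxy-2-methyl-3-oxopropan-2-yl]-4-exo-(1,1-dimethoxyethyl)-4-endo-methylbicyclo[1.1.0]butane-1-carboxylate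
Conditions: Rh2(OAc)4 (1 mol %), toluene, −78 °C to rt, slow addition of 16
Reagents that add atoms: none
Why: Rhodium-carbenoid intramolecular cyclopropanation (bicyclobutanation of a 2-diazopent-4-enoate); the (E)-alkene places the side chain exo stereospecifically, the quaternary tether carbon has no β-hydrogen for a 1,2-shift, and the alkene face should be chosen so that the methyl, not the ketal-bearing carbon, takes the crowded endo position.

Step 11
Reactants: 18 but-2-ynoic acid
Product: 19 (Z)-3-iodobut-2-enoic acid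
Conditions: NaI, AcOH, 110 °C
Reagents that add atoms: sodium iodide, SMILES [Na+].[I-]
Why: Anti hydroiodination of the ynoic acid (iodide conjugate addition, then protonation) should give the (Z)-β-iodo acid.

Step 12
Reactants: 19 (Z)-3-iodobut-2-enoic acid
Product: 21 (Z)-3-iodo-N-methoxy-N-methylbut-2-enamide, via acid chloride 20 (not isolated)
Conditions: (COCl)2, DMF (cat.), CH2Cl2, 0 °C to rt; then MeNH(OMe)·HCl, pyridine, 0 °C
Reagents that add atoms: N,O-dimethylhydroxylamine hydrochloride, SMILES CNOC.Cl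
Why: Acid chloride formation and amidation (Weinreb amide synthesis); the alkene geometry is not touched.

Step 13
Reactants: 17 tert-butyl 2-exo-[(2S)-1-[(tert-butyldiphenylsilyl)oxy]-3-methoxy-2-methyl-3-oxopropan-2-yl]-4-exo-(1,1-dimethoxyethyl)-4-endo-methylbicyclo[1.1.0]butane-1-carboxylate; 21 (Z)-3-iodo-N-methoxy-N-methylbut-2-enamide
Product: 25 tert-butyl (1S,5R,6R,7R)-7-[(2S)-1-[(tert-butyldiphenylsilyl)oxy]-3-methoxy-2-methyl-3-oxopropan-2-yl]-6-(1,1-dimethoxyethyl)-4,6-dimethyl-2-oxobicyclo[3.1.1]hept-3-ene-1-carboxylate, via alkenylmagnesium chloride 22 (not isolated), via magnesium ester enolate 23 (not isolated), via magnesium hemiaminal 24 (not isolated)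
Conditions: 21, i-PrMgCl·LiCl, THF, −40 °C; then CuBr·SMe2 (20 mol %), PBu3, 17, THF, −78 to 0 °C; aq. NH4Cl
Reagents that add atoms: none
Why: Iodine–magnesium exchange gives the chelate-stabilised (Z)-alkenylmagnesium 22, which after transmetalation to copper adds to the unsubstituted bridgehead C4 of 17 along the axis of the strained central bond (homoconjugate addition), breaking C4–C11 and forming C3–C4 together with the ester enolate 23; this enolate attacks the cis-placed Weinreb amide to form C1–C11, and the N,O-chelated adduct 24 releases the enone only on quench, which shields it from a second addition. The closest known reaction types are the copper-catalysed homoconjugate addition of Grignard reagents to bicyclobutane carboxylates with trapping of the enolate by an electrophile, and the acylation of ester enolates by Weinreb amides. The six-membered enone ring (C1, C2, C3, C4, C5 or C10, C11) closes by 6-exo-trig attack of the exocyclic enolate carbon C11 on the amide carbonyl, possible because the monocyclic cyclobutane intermediate can pucker to bring the C4 alkenyl group over the C11 p-orbital and because the alkene is Z. C4 is set by backside attack (inversion), which puts the new bridge cis to the former endo groups (H on C5, methyl on C10) and trans to both exo side chains; C11 is a planar enolate and is fixed by ring closure in the only bridged geometry available. The step needs attack at C4 and not at the other esters, secured by strain release at the bridgehead, by the neopentyl shielding of the methyl ester and by the low electrophilicity of the tert-butyl ester; low temperature should limit self-condensation of 22.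

Step 14
Reactants: 25 tert-butyl (1S,5R,6R,7R)-7-[(2S)-1-[(tert-butyldiphenylsilyl)oxy]-3-methoxy-2-methyl-3-oxopropan-2-yl]-6-(1,1-dimethoxyethyl)-4,6-dimethyl-2-oxobicyclo[3.1.1]hept-3-ene-1-carboxylate
Product: 26 (1S,5R,6R,7R)-6-acetyl-7-[(2S)-1-[(tert-butyldiphenylsilyl)oxy]-3-methoxy-2-methyl-3-oxopropan-2-yl]-4,6-dimethyl-2-oxobicyclo[3.1.1]hept-3-ene-1-carboxylic acid
Conditions: CF3CO2H, CH2Cl2, H2O (10:10:1), 0 °C to rt
Reagents that add atoms: water, SMILES O
Why: Acidolysis removes the tert-butyl ester as isobutene and hydrolyses the dimethyl ketal in the same pot; the silyl ether and methyl ester should survive, and the bridgehead β-keto acid cannot decarboxylate through an anti-Bredt enol.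

Step 15
Reactants: 26 (1S,5R,6R,7R)-6-acetyl-7-[(2S)-1-[(tert-butyldiphenylsilyl)oxy]-3-methoxy-2-methyl-3-oxopropan-2-yl]-4,6-dimethyl-2-oxobicyclo[3.1.1]hept-3-ene-1-carboxylic acid
Product: 27 methyl (2S)-2-[(1R,5R,6R,7S)-6-acetyl-4,6-dimethyl-2-oxobicyclo[3.1.1]hept-3-en-7-yl]-3-[(tert-butyldiphenylsilyl)oxy]-2-methylpropanoate
Conditions: 9-mesityl-10-phenylacridinium tetrafluoroborate (5 mol %), PhSSPh (10 mol %), i-Pr2NEt (20 mol %), CF3CH2OH, 450 nm LEDs, rt
Reagents that add atoms: none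
Why: Photoredox hydrodecarboxylation; the carboxylate is oxidised, loses CO2 to the bridgehead cyclobutyl radical, and hydrogen-atom transfer from thiophenol gives C11–H, whose configuration is fixed by the bicycle.

Step 16
Reactants: 27 methyl (2S)-2-[(1R,5R,6R,7S)-6-acetyl-4,6-dimethyl-2-oxobicyclo[3.1.1]hept-3-en-7-yl]-3-[(tert-butyldiphenylsilyl)oxy]-2-methylpropanoate
Product: 28 (4R,5S,6S,10R,11R)-15-[(tert-butyldiphenylsilyl)oxy]longipin-2-ene-1,7,9-trione
Conditions: KOt-Bu (2.5 equiv), THF, 0 °C to rt; then AcOH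
Reagents that add atoms: none
Why: Intramolecular Claisen (Dieckmann-type) condensation; the methyl of the acetyl group is the only useful enolisable position, the two arms are held 1,3-cis on the cyclobutane, and deprotonation of the 1,3-diketone should drive closure of the seven-membered ring without touching C6.

Step 17
Reactants: 28 (4R,5S,6S,10R,11R)-15-[(tert-butyldiphenylsilyl)oxy]longipin-2-ene-1,7,9-trione
Product: 29 (4R,5S,6S,10R,11R)-15-hydroxylongipin-2-ene-1,7,9-trione
Conditions: HF·pyridine, pyridine, THF, 0 °C to rt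
Reagents that add atoms: none
Why: Fluoride-mediated desilylation under buffered acidic conditions, which should avoid retro-aldol loss of formaldehyde from the β-hydroxy ketone.

Step 18
Reactants: 29 (4R,5S,6S,10R,11R)-15-hydroxylongipin-2-ene-1,7,9-trione
Product: 30 (4R,5S,6S,7R,9R,10R,11R)-7,9,15-trihydroxylongipin-2-en-1-one
Conditions: Me4NBH(OAc)3 (8 equiv), AcOH/MeCN (1:1), −30 °C to rt; aq. KNaC4H4O6
Reagents that add atoms: none
Why: Hydroxyl-directed triacetoxyborohydride reduction (Evans–Saksena); the C15 alkoxyborohydride should deliver hydride to C7 on the face of the CH2O group (C7–OH cis to the C6 methyl), and the C7 alkoxide then directs delivery to C9 to give the anti 1,3-diol, while the enone carbonyl, which has no 1,3-hydroxyl, is left alone.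

Step 19
Reactants: 30 (4R,5S,6S,7R,9R,10R,11R)-7,9,15-trihydroxylongipin-2-en-1-one
Product: 33 (4R,5S,6S,7R,9R,10R,11R)-7,15-dihydroxy-9-(3-methylbut-2-enoyloxy)longipin-2-en-1-one, via cyclic phenylboronate 31 (not isolated), via acylated phenylboronate 32 (not isolated)
Conditions: PhB(OH)2, MgSO4, toluene, rt; then 3-methylbut-2-enoyl chloride, pyridine, DMAP (cat.), CH2Cl2, 0 °C to rt; then pinacol, rt
Reagents that add atoms: 3-methylbut-2-enoyl chloride, SMILES CC(C)=CC(=O)Cl
Why: Transient boronate protection; phenylboronic acid should tie up the C7/C15 1,3-diol as a six-membered boronate (the trans C7/C9 pair cannot chelate), so that DMAP-catalysed acylation reaches only C9–OH, and exchange with pinacol frees the diol.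

Step 20
Reactants: 33 (4R,5S,6S,7R,9R,10R,11R)-7,15-dihydroxy-9-(3-methylbut-2-enoyloxy)longipin-2-en-1-one
Product: 34 (4R,5S,6S,7R,9R,10R,11R)-15-[(Z)-2-methylbut-2-enoyloxy]-7-hydroxy-9-(3-methylbut-2-enoyloxy)longipin-2-en-1-one
Conditions: angelic acid, 2,4,6-trichlorobenzoyl chloride, Et3N, toluene, rt; then 33, 80 °C
Reagents that add atoms: angelic acid [(Z)-2-methylbut-2-enoic acid], SMILES C/C=C(/C)C(=O)O
Why: Yamaguchi esterification through the mixed anhydride, the usual way to make angelates without Z-to-E isomerisation; the primary C15–OH should react ahead of the hindered secondary C7–OH.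

Step 21
Reactants: 34 (4R,5S,6S,7R,9R,10R,11R)-15-[(Z)-2-methylbut-2-enoyloxy]-7-hydroxy-9-(3-methylbut-2-enoyloxy)longipin-2-en-1-one
Product: 35 (4R,5S,6S,7R,9R,10R,11R)-7-acetoxy-15-[(Z)-2-methylbut-2-enoyloxy]-9-(3-methylbut-2-enoyloxy)longipin-2-en-1-one (CNP0179010.1)
Conditions: Ac2O, pyridine, DMAP (cat.), CH2Cl2, rt
Reagents that add atoms: acetic anhydride, SMILES CC(=O)OC(C)=O
Why: DMAP-catalysed acetylation of the last free alcohol under conditions mild enough that the angelate should not isomerise and the other esters should not migrate.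

Compound list

1 | 3,3-dimethoxybutan-2-one | CC(=O)C(C)(OC)OC | starting material
2 | diethyl [2-[methoxy(methyl)amino]-2-oxoethyl]phosphonate | CCOP(=O)(CC(=O)N(C)OC)OCC | starting material
3 | (E)-N,4,4-trimethoxy-N,3-dimethylpent-2-enamide | CON(C)C(=O)/C=C(\C)C(C)(OC)OC | intermediate
4 | (E)-4,4-dimethoxy-3-methylpent-2-enal | O=C/C=C(\C)C(C)(OC)OC | intermediate
5 | (S)-4-benzyl-3-propanoyl-1,3-oxazolidin-2-one | CCC(=O)N1[C@@H](Cc2ccccc2)COC1=O | starting material
6 | (S)-4-benzyl-3-[(2S,3R,4E)-3-hydroxy-6,6-dimethoxy-2,5-dimethylhept-4-enoyl]-1,3-oxazolidin-2-one | O=C1OC[C@H](Cc2ccccc2)N1C(=O)[C@@H](C)[C@H](O)/C=C(\C)C(C)(OC)OC | intermediate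
7 | methyl (2S,3R,4E)-3-hydroxy-6,6-dimethoxy-2,5-dimethylhept-4-enoate | COC(=O)[C@@H](C)[C@H](O)/C=C(\C)C(C)(OC)OC | intermediate
8 | methyl (2R,3R,4E)-3-hydroxy-2-(hydroxymethyl)-6,6-dimethoxy-2,5-dimethylhept-4-enoate | COC(=O)[C@](C)(CO)[C@H](O)/C=C(\C)C(C)(OC)OC | intermediate
9 | methyl (2R,3R,4E)-2-[(tert-butyldiphenylsilyl)oxymethyl]-3-hydroxy-6,6-dimethoxy-2,5-dimethylhept-4-enoate (silyl ether, not isolated) | COC(=O)[C@](C)(CO[Si](c1ccccc1)(c1ccccc1)C(C)(C)C)[C@H](O)/C=C(\C)C(C)(OC)OC | intermediate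
10 | methyl (2R,3R,4E)-3-acetoxy-2-[(tert-butyldiphenylsilyl)oxymethyl]-6,6-dimethoxy-2,5-dimethylhept-4-enoate | COC(=O)[C@](C)(CO[Si](c1ccccc1)(c1ccccc1)C(C)(C)C)[C@H](OC(C)=O)/C=C(\C)C(C)(OC)OC | intermediate
11 | trimethylsilyl ketene acetal of 10 (3-[1-(trimethylsilyloxy)vinyloxy] ester, not isolated) | COC(=O)[C@](C)(CO[Si](c1ccccc1)(c1ccccc1)C(C)(C)C)[C@H](OC(=C)O[Si](C)(C)C)/C=C(\C)C(C)(OC)OC | intermediate
12 | trimethylsilyl ester of 13 (not isolated) | C[Si](C)(C)OC(=O)C[C@](C)(C(C)(OC)OC)/C=C/[C@@](C)(CO[Si](c1ccccc1)(c1ccccc1)C(C)(C)C)C(=O)OC | intermediate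
13 | (3S,4E,6S)-6-[(tert-butyldiphenylsilyl)oxymethyl]-3-(1,1-dimethoxyethyl)-7-methoxy-3,6-dimethyl-7-oxohept-4-enoic acid | OC(=O)C[C@](C)(C(C)(OC)OC)/C=C/[C@@](C)(CO[Si](c1ccccc1)(c1ccccc1)C(C)(C)C)C(=O)OC | intermediate
14 | 7-tert-butyl 1-methyl (2S,3E,5S)-2-[(tert-butyldiphenylsilyl)oxymethyl]-5-(1,1-dimethoxyethyl)-2,5-dimethylhept-3-enedioate | CC(C)(C)OC(=O)C[C@](C)(C(C)(OC)OC)/C=C/[C@@](C)(CO[Si](c1ccccc1)(c1ccccc1)C(C)(C)C)C(=O)OC | intermediate
15 | 6-(trifluoroacetyl) derivative of 14 (mixture at C6, not isolated) | CC(C)(C)OC(=O)C(C(=O)C(F)(F)F)[C@](C)(C(C)(OC)OC)/C=C/[C@@](C)(CO[Si](c1ccccc1)(c1ccccc1)C(C)(C)C)C(=O)OC | intermediate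
16 | 7-tert-butyl 1-methyl (2S,3E,5R)-2-[(tert-butyldiphenylsilyl)oxymethyl]-6-diazo-5-(1,1-dimethoxyethyl)-2,5-dimethylhept-3-enedioate | CC(C)(C)OC(=O)C(=[N+]=[N-])[C@](C)(C(C)(OC)OC)/C=C/[C@@](C)(CO[Si](c1ccccc1)(c1ccccc1)C(C)(C)C)C(=O)OC | intermediate
17 | tert-butyl 2-exo-[(2S)-1-[(tert-butyldiphenylsilyl)oxy]-3-methoxy-2-methyl-3-oxopropan-2-yl]-4-exo-(1,1-dimethoxyethyl)-4-endo-methylbicyclo[1.1.0]butane-1-carboxylate (absolute configuration as in the SMILES) | CC(C)(C)OC(=O)[C@@]12[C@@H]([C@@](C)(CO[Si](c3ccccc3)(c3ccccc3)C(C)(C)C)C(=O)OC)[C@@H]1[C@@]2(C)C(C)(OC)OC | intermediate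
18 | but-2-ynoic acid | CC#CC(=O)O | starting material
19 | (Z)-3-iodobut-2-enoic acid | C/C(I)=C/C(=O)O | intermediate
20 | (Z)-3-iodobut-2-enoyl chloride (not isolated) | C/C(I)=C/C(=O)Cl | intermediate
21 | (Z)-3-iodo-N-methoxy-N-methylbut-2-enamide | C/C(I)=C/C(=O)N(C)OC | intermediate
22 | (Z)-[4-[methoxy(methyl)amino]-4-oxobut-2-en-2-yl]magnesium chloride (not isolated) | C/C([Mg]Cl)=C/C(=O)N(C)OC | intermediate
23 | chloromagnesium ester enolate of the cyclobutane formed by addition of 22 to 17 (alkenyl group cis to the ring methyl and to H on C2, not isolated) | CC(C)(C)OC(O[Mg]Cl)=C1[C@@H]([C@@](C)(CO[Si](c2ccccc2)(c2ccccc2)C(C)(C)C)C(=O)OC)[C@H](/C(C)=C\C(=O)N(C)OC)[C@@]1(C)C(C)(OC)OC | intermediate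
24 | chloromagnesium N,O-hemiaminal of 25 at C2 (tetrahedral adduct, not isolated) | COC(=O)[C@](C)(CO[Si](c1ccccc1)(c1ccccc1)C(C)(C)C)[C@@H]2[C@@]3(C(=O)OC(C)(C)C)C(O[Mg]Cl)(N(C)OC)C=C(C)[C@@H]2[C@@]3(C)C(C)(OC)OC | intermediate
25 | tert-butyl (1S,5R,6R,7R)-7-[(2S)-1-[(tert-butyldiphenylsilyl)oxy]-3-methoxy-2-methyl-3-oxopropan-2-yl]-6-(1,1-dimethoxyethyl)-4,6-dimethyl-2-oxobicyclo[3.1.1]hept-3-ene-1-carboxylate (6-methyl syn, both side chains anti to the enone bridge) | COC(=O)[C@](C)(CO[Si](c1ccccc1)(c1ccccc1)C(C)(C)C)[C@@H]2[C@@]3(C(=O)OC(C)(C)C)C(=O)C=C(C)[C@@H]2[C@@]3(C)C(C)(OC)OC | intermediate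
26 | (1S,5R,6R,7R)-6-acetyl-7-[(2S)-1-[(tert-butyldiphenylsilyl)oxy]-3-methoxy-2-methyl-3-oxopropan-2-yl]-4,6-dimethyl-2-oxobicyclo[3.1.1]hept-3-ene-1-carboxylic acid | COC(=O)[C@](C)(CO[Si](c1ccccc1)(c1ccccc1)C(C)(C)C)[C@@H]2[C@@]3(C(=O)O)C(=O)C=C(C)[C@@H]2[C@@]3(C)C(C)=O | intermediate
27 | methyl (2S)-2-[(1R,5R,6R,7S)-6-acetyl-4,6-dimethyl-2-oxobicyclo[3.1.1]hept-3-en-7-yl]-3-[(tert-butyldiphenylsilyl)oxy]-2-methylpropanoate | COC(=O)[C@](C)(CO[Si](c1ccccc1)(c1ccccc1)C(C)(C)C)[C@@H]2[C@H]3C(=O)C=C(C)[C@@H]2[C@@]3(C)C(C)=O | intermediate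
28 | (4R,5S,6S,10R,11R)-15-[(tert-butyldiphenylsilyl)oxy]longipin-2-ene-1,7,9-trione | CC(C)(C)[Si](c4ccccc4)(c5ccccc5)OC[C@]1(C)[C@@H]2[C@H]3C(=O)C=C(C)[C@@H]2[C@@]3(C)C(=O)CC1=O | intermediate
29 | (4R,5S,6S,10R,11R)-15-hydroxylongipin-2-ene-1,7,9-trione | OC[C@]1(C)[C@@H]2[C@H]3C(=O)C=C(C)[C@@H]2[C@@]3(C)C(=O)CC1=O | intermediate
30 | (4R,5S,6S,7R,9R,10R,11R)-7,9,15-trihydroxylongipin-2-en-1-one | OC[C@]1(C)[C@@H]2[C@H]3C(=O)C=C(C)[C@@H]2[C@@]3(C)[C@H](O)C[C@H]1O | intermediate
31 | 7,15-O-(phenylboranediyl) derivative of 30 (six-membered boronate, not isolated) | c1ccccc1B2OC[C@]3(C)[C@@H]4[C@H]5C(=O)C=C(C)[C@@H]4[C@@]5(C)[C@H](O)C[C@H]3O2 | intermediate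
32 | 9-O-(3-methylbut-2-enoyl) derivative of 31 (not isolated) | c1ccccc1B2OC[C@]3(C)[C@@H]4[C@H]5C(=O)C=C(C)[C@@H]4[C@@]5(C)[C@H](OC(=O)C=C(C)C)C[C@H]3O2 | intermediate
33 | (4R,5S,6S,7R,9R,10R,11R)-7,15-dihydroxy-9-(3-methylbut-2-enoyloxy)longipin-2-en-1-one | OC[C@]1(C)[C@@H]2[C@H]3C(=O)C=C(C)[C@@H]2[C@@]3(C)[C@H](OC(=O)C=C(C)C)C[C@H]1O | intermediate
34 | (4R,5S,6S,7R,9R,10R,11R)-15-[(Z)-2-methylbut-2-enoyloxy]-7-hydroxy-9-(3-methylbut-2-enoyloxy)longipin-2-en-1-one | C/C=C(/C)C(=O)OC[C@]1(C)[C@@H]2[C@H]3C(=O)C=C(C)[C@@H]2[C@@]3(C)[C@H](OC(=O)C=C(C)C)C[C@H]1O | intermediate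
35 | (4R,5S,6S,7R,9R,10R,11R)-7-acetoxy-15-[(Z)-2-methylbut-2-enoyloxy]-9-(3-methylbut-2-enoyloxy)longipin-2-en-1-one (CNP0179010.1) | C/C=C(/C)C(=O)OC[C@]1(C)[C@@H]2[C@H]3C(=O)C=C(C)[C@@H]2[C@@]3(C)[C@H](OC(=O)C=C(C)C)C[C@H]1OC(C)=O | target

Total step count: 21. Longest linear sequence: 19 steps (steps 1–10 and 13–21); steps 11 and 12 make the alkenyl iodide 21 in a side branch.

Steps most likely to fail

1. Step 13 (key step). The bridgehead of 17 is flanked by two quaternary-substituted wing carbons, so addition may be slow enough for the alkenylcopper to decompose or self-condense. The cascade may also stop after the first bond, the enolate being protonated or aggregated before it reaches the amide. Fallback: setting out from 17 and 21, the same copper-catalysed addition is run and quenched at −78 °C with 2,6-di-tert-butyl-4-methylphenol, and the cyclobutane is isolated as tert-butyl 2-[(2S)-1-[(tert-butyldiphenylsilyl)oxy]-3-methoxy-2-methyl-3-oxopropan-2-yl]-4-(1,1-dimethoxyethyl)-3-[(Z)-4-[methoxy(methyl)amino]-4-oxobut-2-en-2-yl]-4-methylcyclobutane-1-carboxylate F1. In a separate operation the ester enolate is regenerated by deprotonation with KN(SiMe3)2 (THF, −78 to 0 °C), not by strain release, and the Dieckmann-type acylation onto the Weinreb amide should then return to the route at 25.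

2. Step 10. The carbenoid may be diverted into insertion into a methoxy C–H bond of the ketal, or facial control at the alkene may be lost so that the ketal-bearing carbon ends endo. Fallback: setting out from 14, the alkene face is chosen by the catalyst in a Shi epoxidation (fructose-derived ketone of the required enantiomeric series, KHSO5, K2CO3, MeCN/dimethoxymethane/buffer, 0 °C), which should give the trans-epoxide 7-tert-butyl 1-methyl 2-[(tert-butyldiphenylsilyl)oxymethyl]-5-(1,1-dimethoxyethyl)-3,4-epoxy-2,5-dimethylheptanedioate F2. The ester enolate (LiN(SiMe3)2, THF, −78 to 0 °C) then opens the epoxide in a 3-exo closure with inversion to the cyclopropyl carbinol tert-butyl 3-(1,1-dimethoxyethyl)-2-[1-hydroxy-2-[(tert-butyldiphenylsilyl)oxymethyl]-3-methoxy-2-methyl-3-oxopropyl]-3-methylcyclopropane-1-carboxylate F3 (carbinol chain cis to the ring methyl). Mesylation (MeSO2Cl, Et3N, CH2Cl2, 0 °C) gives the methanesulfonate of this carbinol F4, and KN(SiMe3)2 (THF, −78 °C to rt) closes the second three-membered ring by displacement with inversion (1,3-ring closure of a cyclopropyl ester enolate), returning to the route at 17. This last displacement at a neopentyl centre is itself slow.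

3. Step 16. The methyl ketone enolate has to attack an ester on a quaternary carbon; under equilibrating alkoxide conditions the enolate may instead drain into the dienolate of the enone and into intermolecular condensation. Fallback: setting out from 27, the methyl ester is cleaved with Me3SnOH (1,2-dichloroethane, 80 °C) to (2S)-2-[(1R,5R,6R,7S)-6-acetyl-4,6-dimethyl-2-oxobicyclo[3.1.1]hept-3-en-7-yl]-3-[(tert-butyldiphenylsilyl)oxy]-2-methylpropanoic acid F5. 1,1′-Carbonyldiimidazole (THF, rt) converts it into the acyl imidazole 1-[(2S)-2-[(1R,5R,6R,7S)-6-acetyl-4,6-dimethyl-2-oxobicyclo[3.1.1]hept-3-en-7-yl]-3-[(tert-butyldiphenylsilyl)oxy]-2-methylpropanoyl]imidazole F6. Kinetic enolisation of the methyl ketone (LiN(SiMe3)2, THF, −78 °C) and acylation by this far more reactive acyl donor should then return to the route at 28.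

Further compounds

F1 | step 13 | tert-butyl 2-[(2S)-1-[(tert-butyldiphenylsilyl)oxy]-3-methoxy-2-methyl-3-oxopropan-2-yl]-4-(1,1-dimethoxyethyl)-3-[(Z)-4-[methoxy(methyl)amino]-4-oxobut-2-en-2-yl]-4-methylcyclobutane-1-carboxylate | CC(C)(C)OC(=O)C1[C@@H]([C@@](C)(CO[Si](c2ccccc2)(c2ccccc2)C(C)(C)C)C(=O)OC)[C@H](/C(C)=C\C(=O)N(C)OC)[C@@]1(C)C(C)(OC)OC
F2 | step 10 | 7-tert-butyl 1-methyl 2-[(tert-butyldiphenylsilyl)oxymethyl]-5-(1,1-dimethoxyethyl)-3,4-epoxy-2,5-dimethylheptanedioate (trans-epoxide, configuration as in the SMILES) | CC(C)(C)OC(=O)C[C@](C)(C(C)(OC)OC)[C@H]1O[C@@H]1[C@@](C)(CO[Si](c2ccccc2)(c2ccccc2)C(C)(C)C)C(=O)OC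
F3 | step 10 | tert-butyl 3-(1,1-dimethoxyethyl)-2-[1-hydroxy-2-[(tert-butyldiphenylsilyl)oxymethyl]-3-methoxy-2-methyl-3-oxopropyl]-3-methylcyclopropane-1-carboxylate (carbinol chain cis to the ring methyl) | CC(C)(C)OC(=O)C1[C@](C)(C(C)(OC)OC)[C@H]1[C@H](O)[C@@](C)(CO[Si](c2ccccc2)(c2ccccc2)C(C)(C)C)C(=O)OC
F4 | step 10 | methanesulfonate of F3 | CC(C)(C)OC(=O)C1[C@](C)(C(C)(OC)OC)[C@H]1[C@H](OS(C)(=O)=O)[C@@](C)(CO[Si](c2ccccc2)(c2ccccc2)C(C)(C)C)C(=O)OC
F5 | step 16 | (2S)-2-[(1R,5R,6R,7S)-6-acetyl-4,6-dimethyl-2-oxobicyclo[3.1.1]hept-3-en-7-yl]-3-[(tert-butyldiphenylsilyl)oxy]-2-methylpropanoic acid | OC(=O)[C@](C)(CO[Si](c1ccccc1)(c1ccccc1)C(C)(C)C)[C@@H]2[C@H]3C(=O)C=C(C)[C@@H]2[C@@]3(C)C(C)=O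
F6 | step 16 | 1-[(2S)-2-[(1R,5R,6R,7S)-6-acetyl-4,6-dimethyl-2-oxobicyclo[3.1.1]hept-3-en-7-yl]-3-[(tert-butyldiphenylsilyl)oxy]-2-methylpropanoyl]imidazole | O=C(n1ccnc1)[C@](C)(CO[Si](c2ccccc2)(c2ccccc2)C(C)(C)C)[C@@H]3[C@H]4C(=O)C=C(C)[C@@H]3[C@@]4(C)C(C)=O
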